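**Retrosynthetic overview**
1. The seven-membered ring is closed last, at C9–C10, by an intramolecular B-alkyl Suzuki–Miyaura coupling (C8=C9 vinyl group plus C10 vinyl iodide), which also leaves the exocyclic methylene; the C4 methyl then comes from an enol triflate.
2. The cyclopentane ring is bought as (S)-4-silyloxycyclopentenone; C1–C10 and C5–C6 are formed in one three-component conjugate addition–aldol coupling with a 1-silylvinyl copper reagent and an oxolane aldehyde (C6–C9, C11–C15).
3. The oxolane aldehyde comes from geraniol by Sharpless and Shi epoxidation and the key cascade: a vinyl copper reagent opens the 2,3-epoxy alcohol at C7, the freed C11 alkoxide closes the oxolane on C14 (O–C14 bond), and acetic anhydride caps the C15 oxygen.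
4. Enabling feature: the oxolane oxygen sits on the quaternary carbon C11, whose neighbour C7 carries the carbinol carbon C6 and which is 1,4 to C14; C6–C7–C11(Me)–C12–C13–C14–C15Me2 is the geraniol skeleton, so the oxygens at C11 and C14/C15 can be stored as the two epoxides of 2,3:6,7-diepoxygeraniol.
5. Ring order: oxolane (step 3), cyclopentane joined (step 6), seven-membered ring (step 11).

Key step: step 3

Remark: atom numbers follow the target: C1/C5 ring fusion, C2–C4 cyclopentene (methyl on C4), C6 carbinol, C7–C10 rest of the seven-membered ring (exocyclic methylene on C10), oxolane O–C11(Me)–C12–C13–C14, C15 = CMe2OAc. It is assumed that the L-fructose-derived epoxidation ketone and (S)-4-(tert-butyldimethylsilyloxy)cyclopent-2-enone are purchasable in enantiopure form.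

Step 1
Reactants: 1 geraniol
Product: 2 [(2S,3S)-3-methyl-3-(4-methylpent-3-en-1-yl)oxiran-2-yl]methanol
Conditions: Ti(OiPr)4 (5 mol%), L-(+)-diethyl tartrate (6 mol%), t-BuOOH, 4 Å molecular sieves, CH2Cl2, −20 °C
Reagents that add atoms: tert-butyl hydroperoxide CC(C)(C)OO
Why: Sharpless asymmetric epoxidation: the titanium–L-(+)-tartrate catalyst should deliver oxygen only to the allylic olefin and give the (2S,3S)-epoxide, which fixes C11 and prepares C7.

Step 2
Reactants: 2 [(2S,3S)-3-methyl-3-(4-methylpent-3-en-1-yl)oxiran-2-yl]methanol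
Product: 3 [(2S,3S)-3-{2-[(2S)-3,3-dimethyloxiran-2-yl]ethyl}-3-methyloxiran-2-yl]methanol
Conditions: 1,2:4,5-di-O-isopropylidene-β-L-erythro-2,3-hexodiulo-2,6-pyranose (30 mol%), KHSO5 (as 2KHSO5·KHSO4·K2SO4), K2CO3, Bu4NHSO4 (cat.), MeCN/CH2(OMe)2/aq. Na2B4O7 buffer, 0 °C
Reagents that add atoms: potassium peroxymonosulfate [K+].OOS(=O)(=O)[O-]
Why: Shi epoxidation: the chiral dioxirane from the L-fructose-derived ketone should epoxidise the remaining trisubstituted olefin under reagent control to the (6S)-epoxide, the sense opposite to that of the D-fructose catalyst.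

Step 3
Reactants: 3 [(2S,3S)-3-{2-[(2S)-3,3-dimethyloxiran-2-yl]ethyl}-3-methyloxiran-2-yl]methanol
Product: 6 (2R)-2-[(2S,5R)-5-(2-acetoxypropan-2-yl)-2-methyloxolan-2-yl]but-3-en-1-yl acetate, via ring-opened C11 magnesium alkoxide 4 (not isolated), via oxolane C15 magnesium alkoxide 5 (not isolated)
Conditions: CH2=CHMgBr (5 equiv), CuI (20 mol%), THF, −30 to 0 °C then 23 °C; then Ac2O (8 equiv), 4-(dimethylamino)pyridine (20 mol%), 0 to 23 °C
Reagents that add atoms: vinylmagnesium bromide C=C[Mg]Br; acetic anhydride CC(=O)OC(C)=O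
Why: The first equivalent of CH2=CHMgBr turns the C6 hydroxyl into its magnesium alkoxide, and the vinylcopper species formed from CuI then opens the neighbouring epoxide by SN2 attack at C7 (C11 is fully substituted and closed to attack) with inversion, which sets C7 and frees the tertiary C11 alkoxide 4. This alkoxide attacks C14 of the distal epoxide in a 5-exo-tet closure with inversion, forming the oxolane O–C14 bond and the C15 alkoxide 5, and acetic anhydride then acetylates both alkoxides, so the tertiary acetate of the target is installed in the same flask. The closest known reaction types are the copper-mediated C2-selective opening of 3,3-disubstituted 2,3-epoxy alcohols to 1,3-diols and the nucleophile-triggered conversion of 1,5-bis-epoxides into 2,5-disubstituted oxolanes. C11 is carried unchanged from the Sharpless step, C7 follows from anti opening at the (2S)-epoxide carbon, and C14 from inversion at the (S)-configured distal epoxide carbon, so the 2,5-cis oxolane should form stereospecifically. The step needs site selectivity between the two epoxides, which the alkoxide-assisted reactivity of the epoxy alcohol and the inertness of an isolated trisubstituted epoxide towards the copper reagent at or below 0 °C should secure, and exo over endo closure, which anionic attack at the less substituted C14 should secure.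

Step 4
Reactants: 6 (2R)-2-[(2S,5R)-5-(2-acetoxypropan-2-yl)-2-methyloxolan-2-yl]but-3-en-1-yl acetate
Product: 7 2-[(2R,5S)-5-[(2R)-1-hydroxybut-3-en-2-yl]-5-methyloxolan-2-yl]propan-2-yl acetate
Conditions: K2CO3 (0.2 equiv), MeOH, 0 °C
Reagents that add atoms: none
Why: Base-catalysed transesterification should cleave the unhindered primary acetate much faster than the tertiary one, and no stereocentre is touched.

Step 5
Reactants: 7 2-[(2R,5S)-5-[(2R)-1-hydroxybut-3-en-2-yl]-5-methyloxolan-2-yl]propan-2-yl acetate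
Product: 8 2-[(2R,5S)-5-methyl-5-[(2S)-1-oxobut-3-en-2-yl]oxolan-2-yl]propan-2-yl acetate
Conditions: Dess–Martin periodinane, NaHCO3, CH2Cl2, 0 °C; used at once
Reagents that add atoms: none
Why: Dess–Martin oxidation under buffered, amine-free conditions should give the α-branched aldehyde without epimerisation at C7 or migration of the vinyl double bond into conjugation.

Step 6
Reactants: 8 2-[(2R,5S)-5-methyl-5-[(2S)-1-oxobut-3-en-2-yl]oxolan-2-yl]propan-2-yl acetate; 9 (4S)-4-(tert-butyldimethylsilyloxy)cyclopent-2-en-1-one; 10 (1-bromoethenyl)trimethylsilane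
Product: 14 aldol adduct: 2,3-trans-3,4-trans-4-(tert-butyldimethylsilyloxy)-3-[1-(trimethylsilyl)ethenyl]cyclopentanone carrying at ring position 2 the CH(OH)–CH(CH=CH2)–oxolane chain of 8 (C1 C5 C6 C7 C11 C14 as in the target; C2–OSi trans to C1), via vinyllithium 11 (not isolated), via organocopper 12 (not isolated), via copper enolate 13 (not isolated)
Conditions: 10, t-BuLi (2 equiv), Et2O, −78 °C; CuI, PBu3, −78 °C; 9, −78 °C; then 8, −78 °C; aq. NH4Cl
Reagents that add atoms: none
Why: Three-component conjugate addition–aldol coupling: the organocopper reagent adds to C1 anti to the C2 silyloxy group, the regiodefined enolate attacks aldehyde 8 anti to the new C1 substituent (setting C5), and the closed Zimmerman–Traxler transition state of the ring (E)-enolate (5,6-anti) together with Felkin–Anh control by the quaternary C11 group (matched pair) should set C6.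

Step 7
Reactants: 14 aldol adduct
Product: 15 C6 tert-butyldimethylsilyl ether of 14
Conditions: t-BuMe2SiOTf, 2,6-lutidine, CH2Cl2, −78 to 0 °C
Reagents that add atoms: tert-butyldimethylsilyl trifluoromethanesulfonate CC(C)(C)[Si](C)(C)OS(=O)(=O)C(F)(F)F
Why: Silyl ether formation protects the aldol hydroxyl and blocks retro-aldol cleavage without affecting any stereocentre.

Step 8
Reactants: 15 C6 tert-butyldimethylsilyl ether of 14
Product: 16 4,5-trans-cyclopent-2-en-1-one (C4=O, C2=C3) with the 1-(trimethylsilyl)ethenyl group on C1 and the silyloxy-bearing side chain on C5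
Conditions: 1,8-diazabicyclo[5.4.0]undec-7-ene, CH2Cl2, 0 °C
Reagents that add atoms: none
Why: E1cB β-elimination of the C2 silyloxy group, the usual way to 4-substituted cyclopentenones, should give the enone because only the unhindered C3 methylene is deprotonated, leaving C1 and C5 intact.

Step 9
Reactants: 16 4,5-trans-cyclopentenone with 1-(trimethylsilyl)ethenyl group
Product: 17 4,5-trans-cyclopentenone with 1-iodoethenyl group on C1
Conditions: N-iodosuccinimide, MeCN/ClCH2CN (4:1), 23 °C
Reagents that add atoms: N-iodosuccinimide O=C1CCC(=O)N1I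
Why: Iododesilylation (ipso substitution of the 1,1-disubstituted vinylsilane) should give the 2-iodoalkene, since the enone and the monosubstituted vinyl group are too poorly nucleophilic to compete.

Step 10
Reactants: 17 4,5-trans-cyclopentenone with 1-iodoethenyl group
Product: 19 C4 tert-butyldimethylsilyl enol ether (C3=C4) with C10 vinyl iodide and C8=C9 vinyl group, via lithium enolate 18 (not isolated)
Conditions: LiBH(s-Bu)3, THF, −78 °C; then t-BuMe2SiCl, HMPA, −78 to 23 °C
Reagents that add atoms: tert-butyldimethylsilyl chloride CC(C)(C)[Si](C)(C)Cl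
Why: Conjugate hydride reduction of the β-unsubstituted cyclopentenone by the bulky borohydride, then O-silylation of the regiodefined enolate, should mask the ketone as the C3=C4 enol ether, and no stereocentre is formed.

Step 11
Reactants: 19 silyl enol ether with C10 vinyl iodide and C8=C9 vinyl group
Product: 21 trans-fused hydroazulene with C10 exocyclic methylene, C4 silyl enol ether and C6 silyl ether, via C9 alkylborane 20 (not isolated)
Conditions: 9-borabicyclo[3.3.1]nonane dimer, THF, 23 °C; then PdCl2(dppf) (10 mol%), AsPh3 (20 mol%), Cs2CO3, DMF/THF/H2O, 23 to 50 °C, 2 mM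
Reagents that add atoms: none
Why: Intramolecular B-alkyl Suzuki–Miyaura coupling: the borane should hydroborate only the monosubstituted C8=C9 olefin at C9, and palladium-catalysed coupling with the C10 vinyl iodide should close the seven-membered ring and leave the exocyclic methylene, the trans ring fusion having been fixed in step 6.

Step 12
Reactants: 21 hydroazulene silyl enol ether
Product: 22 C4 enol triflate (C3=C4) of the hydroazulene, C6 silyl ether retained
Conditions: CsF, PhNTf2, 1,2-dimethoxyethane, 23 °C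
Reagents that add atoms: N-phenylbis(trifluoromethanesulfonimide) O=S(=O)(N(c1ccccc1)S(=O)(=O)C(F)(F)F)C(F)(F)F
Why: Fluoride cleavage of the silyl enol ether in the presence of the triflating agent (enolate triflation) should give the C3=C4 enol triflate regiospecifically while the alkyl silyl ether survives.

Step 13
Reactants: 22 hydroazulene enol triflate
Product: 23 C6 tert-butyldimethylsilyl ether of the target
Conditions: MeZnCl, Pd(PPh3)4 (5 mol%), THF, 23 to 50 °C
Reagents that add atoms: methylzinc chloride C[Zn]Cl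
Why: Negishi cross-coupling of the enol triflate should install the C4 methyl group with the double bond held at C3=C4, and the acetate and the exocyclic olefin are tolerated.

Step 14
Reactants: 23 C6 tert-butyldimethylsilyl ether of the target
Product: 24 target, CNP0302132.4
Conditions: HF·pyridine, pyridine, THF, 0 to 23 °C
Reagents that add atoms: none
Why: Fluoride-mediated desilylation should free the C6 hydroxyl without touching the tertiary acetate or the olefins.

**Compound list**
1 | geraniol, (2E)-3,7-dimethylocta-2,6-dien-1-ol | CC(C)=CCC/C(C)=C/CO | starting material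
2 | [(2S,3S)-3-methyl-3-(4-methylpent-3-en-1-yl)oxiran-2-yl]methanol | OC[C@@H]1O[C@@]1(C)CCC=C(C)C | intermediate
3 | [(2S,3S)-3-{2-[(2S)-3,3-dimethyloxiran-2-yl]ethyl}-3-methyloxiran-2-yl]methanol | OC[C@@H]1O[C@@]1(C)CC[C@@H]1OC1(C)C | intermediate
4 | bis(bromomagnesium) salt of (2R,3S)-5-[(2S)-3,3-dimethyloxiran-2-yl]-2-ethenyl-3-methylpentane-1,3-diol | C=C[C@H](CO[Mg]Br)[C@@](C)(O[Mg]Br)CC[C@@H]1OC1(C)C | intermediate
5 | bis(bromomagnesium) salt of (2R)-2-[(2S,5R)-5-(2-hydroxypropan-2-yl)-2-methyloxolan-2-yl]but-3-en-1-ol | C=C[C@@H]([C@]1(C)CC[C@H](C(C)(C)O[Mg]Br)O1)CO[Mg]Br | intermediate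
6 | (2R)-2-[(2S,5R)-5-(2-acetoxypropan-2-yl)-2-methyloxolan-2-yl]but-3-en-1-yl acetate | C=C[C@@H]([C@]1(C)CC[C@H](C(C)(C)OC(C)=O)O1)COC(C)=O | intermediate
7 | 2-[(2R,5S)-5-[(2R)-1-hydroxybut-3-en-2-yl]-5-methyloxolan-2-yl]propan-2-yl acetate | C=C[C@@H]([C@]1(C)CC[C@H](C(C)(C)OC(C)=O)O1)CO | intermediate
8 | 2-[(2R,5S)-5-methyl-5-[(2S)-1-oxobut-3-en-2-yl]oxolan-2-yl]propan-2-yl acetate | C=C[C@@H]([C@]1(C)CC[C@H](C(C)(C)OC(C)=O)O1)C=O | intermediate
9 | (4S)-4-(tert-butyldimethylsilyloxy)cyclopent-2-en-1-one | O=C1C=C[C@@H](O[Si](C)(C)C(C)(C)C)C1 | starting material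
10 | (1-bromoethenyl)trimethylsilane | C=C(Br)[Si](C)(C)C | starting material
11 | [1-(trimethylsilyl)ethenyl]lithium | [Li]C(=C)[Si](C)(C)C | intermediate
12 | [1-(trimethylsilyl)ethenyl]copper–tributylphosphine complex | C=C([Cu])[Si](C)(C)C.CCCCP(CCCC)CCCC | intermediate
13 | copper (3S,4S)-4-(tert-butyldimethylsilyloxy)-3-[1-(trimethylsilyl)ethenyl]cyclopent-1-en-1-olate | C=C([Si](C)(C)C)[C@H]1C=C(O[Cu])C[C@@H]1O[Si](C)(C)C(C)(C)C | intermediate
14 | aldol adduct: cyclopentanone (C4=O) with C5 side chain CH(OH)–CH(CH=CH2)–oxolane, C1 1-(trimethylsilyl)ethenyl trans to C5, C2 silyloxy trans to C1; C1, C5, C6, C7, C11, C14 as in the target | C=C[C@@H]([C@]1(C)CC[C@H](C(C)(C)OC(C)=O)O1)[C@@H](O)[C@@H]2C(=O)C[C@H](O[Si](C)(C)C(C)(C)C)[C@H]2C(=C)[Si](C)(C)C | intermediate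
15 | C6 tert-butyldimethylsilyl ether of 14 | C=C[C@@H]([C@]1(C)CC[C@H](C(C)(C)OC(C)=O)O1)[C@@H](O[Si](C)(C)C(C)(C)C)[C@@H]2C(=O)C[C@H](O[Si](C)(C)C(C)(C)C)[C@H]2C(=C)[Si](C)(C)C | intermediate
16 | 4,5-trans-cyclopent-2-en-1-one (C4=O, C2=C3) with C1 1-(trimethylsilyl)ethenyl and C5 silyloxy side chain; stereocentres as in the target | C=C[C@@H]([C@]1(C)CC[C@H](C(C)(C)OC(C)=O)O1)[C@@H](O[Si](C)(C)C(C)(C)C)[C@@H]2C(=O)C=C[C@H]2C(=C)[Si](C)(C)C | intermediate
17 | as 16 with a 1-iodoethenyl group on C1 | C=C[C@@H]([C@]1(C)CC[C@H](C(C)(C)OC(C)=O)O1)[C@@H](O[Si](C)(C)C(C)(C)C)[C@@H]2C(=O)C=C[C@H]2C(=C)I | intermediate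
18 | lithium C3=C4 enolate from conjugate reduction of 17 | C=C[C@@H]([C@]1(C)CC[C@H](C(C)(C)OC(C)=O)O1)[C@@H](O[Si](C)(C)C(C)(C)C)[C@@H]2C(O[Li])=CC[C@H]2C(=C)I | intermediate
19 | C4 tert-butyldimethylsilyl enol ether (C3=C4) with C10 vinyl iodide and C8=C9 vinyl group; stereocentres as in the target | C=C[C@@H]([C@]1(C)CC[C@H](C(C)(C)OC(C)=O)O1)[C@@H](O[Si](C)(C)C(C)(C)C)[C@@H]2C(O[Si](C)(C)C(C)(C)C)=CC[C@H]2C(=C)I | intermediate
20 | C9 B-alkyl-9-borabicyclo[3.3.1]nonane from 19 | C1CC2CCCC(C1)B2CC[C@@H]([C@]3(C)CC[C@H](C(C)(C)OC(C)=O)O3)[C@@H](O[Si](C)(C)C(C)(C)C)[C@@H]4C(O[Si](C)(C)C(C)(C)C)=CC[C@H]4C(=C)I | intermediate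
21 | trans-fused hydroazulene: C10 exocyclic methylene, C4 silyl enol ether, C6 silyl ether, C7 oxolane; stereocentres as in the target | C=C1CC[C@@H]([C@]2(C)CC[C@H](C(C)(C)OC(C)=O)O2)[C@@H](O[Si](C)(C)C(C)(C)C)[C@@H]2C(O[Si](C)(C)C(C)(C)C)=CC[C@@H]12 | intermediate
22 | C4 enol triflate of the hydroazulene, C6 silyl ether | C=C1CC[C@@H]([C@]2(C)CC[C@H](C(C)(C)OC(C)=O)O2)[C@@H](O[Si](C)(C)C(C)(C)C)[C@@H]2C(OS(=O)(=O)C(F)(F)F)=CC[C@@H]12 | intermediate
23 | C6 tert-butyldimethylsilyl ether of the target | C=C1CC[C@@H]([C@]2(C)CC[C@H](C(C)(C)OC(C)=O)O2)[C@@H](O[Si](C)(C)C(C)(C)C)[C@@H]2C(C)=CC[C@@H]12 | intermediate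
24 | CNP0302132.4 | C=C1CC[C@@H]([C@]2(C)CC[C@H](C(C)(C)OC(C)=O)O2)[C@@H](O)[C@@H]2C(C)=CC[C@@H]12 | target

**Totals**
Total step count: 14. Longest linear sequence: 14 steps (from geraniol; 9 and 10 are bought).

**Steps most likely to fail**

Step 3. The cascade may lose site selectivity (copper reagent attacking the distal epoxide or C11), the epoxy alcohol may undergo base-induced epoxide migration, or acetylation may start before the oxolane has closed. The fallback sets out from 2 and comes back at 6. Compound 2 alone is opened with CH2=CHMgBr/CuI, with no second epoxide present, to give (2R,3S)-2-ethenyl-3,7-dimethyloct-6-ene-1,3-diol F1. Its trisubstituted olefin is epoxidised with the same L-fructose-derived ketone and KHSO5, and camphorsulfonic acid in CH2Cl2 then lets the C11 hydroxyl open the epoxide at C14 (acid-catalysed 5-exo hydroxy-epoxide cyclisation, inversion at C14) to give (2R)-2-[(2S,5R)-5-(2-hydroxypropan-2-yl)-2-methyloxolan-2-yl]but-3-en-1-ol F2. Exhaustive acetylation (Ac2O, Et3N, 4-(dimethylamino)pyridine, 40 °C) should then give 6.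

Step 6. The basic enolate may take a proton from the acidic α-vinyl aldehyde instead of adding to it, which returns the simple conjugate adduct and erodes C7; retro-aldol or β-elimination on work-up is a second risk. The fallback sets out from 9 and 10 and comes back at 14. The conjugate addition of 12 to 9 is run in the presence of Me3SiCl to isolate (3S,4S)-4-(tert-butyldimethylsilyloxy)-1-(trimethylsilyloxy)-3-[1-(trimethylsilyl)ethenyl]cyclopent-1-ene F3. A Mukaiyama aldol reaction of F3 with 8 (BF3·OEt2, CH2Cl2, −78 °C) then forms the C5–C6 bond through a non-basic open transition state, in which the C1 substituent shields one face of the enol ether and Felkin–Anh control operates on the aldehyde, and should give 14 after aqueous work-up.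

Step 11. Transmetalation and closure of the seven-membered ring may be slow, so that oligomerisation, protodeboronation or β-hydride elimination of the alkylborane takes over. The fallback sets out from 19 and comes back at 21. Hydroboration with 9-borabicyclo[3.3.1]nonane and oxidation with NaBO3·4H2O should give the C9 primary alcohol F4. Appel iodination (I2, PPh3, imidazole) should give the C9 primary iodide F5. Zinc insertion (Zn, LiCl, THF), selective for the alkyl iodide, gives the alkylzinc iodide F6, and an intramolecular Negishi coupling with Pd(PPh3)4 under high dilution should then close the ring to 21.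

**Further compounds**
F1 | step 3 | (2R,3S)-2-ethenyl-3,7-dimethyloct-6-ene-1,3-diol | C=C[C@H](CO)[C@@](C)(O)CCC=C(C)C
F2 | step 3 | (2R)-2-[(2S,5R)-5-(2-hydroxypropan-2-yl)-2-methyloxolan-2-yl]but-3-en-1-ol | C=C[C@@H]([C@]1(C)CC[C@H](C(C)(C)O)O1)CO
F3 | step 6 | (3S,4S)-4-(tert-butyldimethylsilyloxy)-1-(trimethylsilyloxy)-3-[1-(trimethylsilyl)ethenyl]cyclopent-1-ene | C=C([Si](C)(C)C)[C@H]1C=C(O[Si](C)(C)C)C[C@@H]1O[Si](C)(C)C(C)(C)C
F4 | step 11 | C9 primary alcohol from hydroboration–oxidation of 19 | OCC[C@@H]([C@]1(C)CC[C@H](C(C)(C)OC(C)=O)O1)[C@@H](O[Si](C)(C)C(C)(C)C)[C@@H]2C(O[Si](C)(C)C(C)(C)C)=CC[C@H]2C(=C)I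
F5 | step 11 | C9 primary iodide | ICC[C@@H]([C@]1(C)CC[C@H](C(C)(C)OC(C)=O)O1)[C@@H](O[Si](C)(C)C(C)(C)C)[C@@H]2C(O[Si](C)(C)C(C)(C)C)=CC[C@H]2C(=C)I
F6 | step 11 | C9 alkylzinc iodide | I[Zn]CC[C@@H]([C@]1(C)CC[C@H](C(C)(C)OC(C)=O)O1)[C@@H](O[Si](C)(C)C(C)(C)C)[C@@H]2C(O[Si](C)(C)C(C)(C)C)=CC[C@H]2C(=C)I
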